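## Retrosynthetic overview

1. The target is cut at the C6 ester: core alcohol 18 plus (R)-2,3-dihydroxy-2-methylpropanoic acid, joined last as its bis-silylated acid chloride.
2. Core 18 comes from bromide 16 by one CrCl2-mediated intramolecular SE2′ allylation (C6–C7). This closes the ten-membered ring, creates the α-methylene-γ-lactone and sets C6 and C7 from C8.
3. Butenolide 14 comes from 2-silyloxyfuran 13 and allylic carbonate 9 by an enantioselective, palladium-catalysed dearomative γ-allylation (C8–C9). This is the key step and sets C8, the only catalyst-controlled stereocentre.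
4. Carbonate 9 is built from triethyl phosphonoacetate, homoprenyl bromide and glyoxal mono-acetal (HWE fixes the C4=C5 geometry, SeO2 oxidises C9). Furan 13 comes from furan-3-ylmethanol.
5. Ring order: aromatic furan → butenolide (dearomatised) → ten-membered carbocycle and saturated lactone together.

Assumption: atom labels C1–C15 follow germacrane numbering (C12 = lactone carbonyl on O8, C15 = acetoxymethyl carbon); ordinary reagents are named on the Conditions lines and are not numbered.

## Route

Step 1
Reactants: 1 triethyl phosphonoacetate; 2 5-bromo-2-methylpent-2-ene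
Product: 3 ethyl 2-(diethoxyphosphoryl)-6-methylhept-5-enoate (racemic)
Conditions: NaH, DMSO, 25 → 60 °C (1 in 1.5-fold excess)
Reagents that add atoms: none
Why: SN2 C-alkylation of the stabilised phosphonoacetate carbanion by an unhindered primary bromide; the new centre is racemic and disappears in step 2.

Step 2
Reactants: 3 ethyl 2-(diethoxyphosphoryl)-6-methylhept-5-enoate; 4 2,2-dimethoxyacetaldehyde (60 % aqueous solution)
Product: 5 ethyl (2E)-4,4-dimethoxy-2-(4-methylpent-3-en-1-yl)but-2-enoate
Conditions: Ba(OH)2·8H2O, THF/H2O, 25 °C; minor Z isomer removed by chromatography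
Reagents that add atoms: none
Why: Horner–Wadsworth–Emmons olefination under water-tolerant conditions places the ester (future C15) trans to the aldehyde-derived carbon (future C6), which is the ring-cis C4=C5 geometry of the target.

Step 3
Reactants: 5 ethyl (2E)-4,4-dimethoxy-2-(4-methylpent-3-en-1-yl)but-2-enoate
Product: 6 (2E)-4,4-dimethoxy-2-(4-methylpent-3-en-1-yl)but-2-en-1-ol
Conditions: i-Bu2AlH (2.2 equiv), CH2Cl2, −78 °C; Rochelle salt work-up
Reagents that add atoms: none
Why: 1,2-reduction of the conjugated ester to the allylic alcohol leaves acetal and olefins untouched; no stereocentre is formed.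

Step 4
Reactants: 6 (2E)-4,4-dimethoxy-2-(4-methylpent-3-en-1-yl)but-2-en-1-ol
Product: 7 (2E)-4,4-dimethoxy-2-(4-methylpent-3-en-1-yl)but-2-en-1-yl acetate
Conditions: Ac2O, pyridine, DMAP (cat.), CH2Cl2, 0 → 25 °C
Reagents that add atoms: acetic anhydride CC(=O)OC(C)=O
Why: DMAP-catalysed acetylation of a primary alcohol installs the C15 acetate of the target.

Step 5
Reactants: 7 (2E)-4,4-dimethoxy-2-(4-methylpent-3-en-1-yl)but-2-en-1-yl acetate
Product: 8 (2E)-2-[(3E)-5-hydroxy-4-methylpent-3-en-1-yl]-4,4-dimethoxybut-2-en-1-yl acetate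
Conditions: SeO2 (0.3 equiv), t-BuOOH (anhydrous, in decane, 3 equiv), CH2Cl2, 0 → 25 °C; stopped at partial conversion, 7 recycled
Reagents that add atoms: tert-butyl hydroperoxide CC(C)(C)OO; selenium dioxide O=[Se]=O
Why: Selenium dioxide allylic oxidation (ene reaction, then 2,3-sigmatropic shift) attacks the E-methyl of the electron-rich terminal olefin and gives the (E)-allylic alcohol (C9), while the other olefin is deactivated by its allylic acetate and acetal.

Step 6
Reactants: 8 (2E)-2-[(3E)-5-hydroxy-4-methylpent-3-en-1-yl]-4,4-dimethoxybut-2-en-1-yl acetate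
Product: 9 (2E)-4,4-dimethoxy-2-{(3E)-5-[(methoxycarbonyl)oxy]-4-methylpent-3-en-1-yl}but-2-en-1-yl acetate
Conditions: ClCO2Me, pyridine, CH2Cl2, 0 °C
Reagents that add atoms: methyl chloroformate COC(Cl)=O
Why: O-acylation of the primary allylic alcohol gives a carbonate that ionises far faster with zerovalent palladium than the C15 acetate.

Step 7
Reactants: 10 furan-3-ylmethanol
Product: 12 3-(hydroxymethyl)furan-2(5H)-one, via lithiated dimethyl furan-2-ylboronate 11 (not isolated)
Conditions: n-BuLi (2.2 equiv), THF, −78 → 0 °C; B(OMe)3, −78 → 25 °C; then 30 % H2O2, AcOH, 0 → 25 °C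
Reagents that add atoms: hydrogen peroxide OO
Why: Alkoxide-directed ortho-lithiation at C2 of the furan, borylation and oxidative C–B to C–O conversion give the 2-hydroxyfuran, which tautomerises to the conjugated butenolide.

Step 8
Reactants: 12 3-(hydroxymethyl)furan-2(5H)-one
Product: 13 triethyl({3-[(triethylsilyloxy)methyl]furan-2-yl}oxy)silane
Conditions: Et3SiOTf (2.2 equiv), Et3N, CH2Cl2, 0 °C
Reagents that add atoms: triethylsilyl trifluoromethanesulfonate CC[Si](CC)(CC)OS(=O)(=O)C(F)(F)F
Why: Silylation of the alcohol and soft enolisation/O-silylation of the butenolide give the aromatic 2-silyloxyfuran, the nucleophile for the key step.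

Step 9 (key step)
Reactants: 9 (2E)-4,4-dimethoxy-2-{(3E)-5-[(methoxycarbonyl)oxy]-4-methylpent-3-en-1-yl}but-2-en-1-yl acetate; 13 triethyl({3-[(triethylsilyloxy)methyl]furan-2-yl}oxy)silane (1.3 equiv)
Product: 14 (2E)-4,4-dimethoxy-2-[(3E)-4-methyl-5-{(2S)-5-oxo-4-[(triethylsilyloxy)methyl]-2,5-dihydrofuran-2-yl}pent-3-en-1-yl]but-2-en-1-yl acetate
Conditions: Pd2(dba)3·CHCl3 (2.5 mol %), (R,R)-DACH-phenyl Trost ligand (7.5 mol %), tetrabutylammonium difluorotriphenylsilicate (20 mol %), toluene, 0 → 25 °C
Reagents that add atoms: none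
Why: Proposed new method: the zerovalent palladium–ligand complex ionises the carbonate to a syn π-allyl cation, the released methoxide (relayed by the fluorosilicate) desilylates 13 to the aromatic 2-furanolate, and this attacks the unsubstituted allyl terminus through C5 from the face left open by the chiral pocket, so the furan is dearomatised, C8–C9 is formed with the E-olefin retained and C8 is set as S (the ligand antipode is used if the observed sense is opposite); the closest known chemistry is the Tsuji–Trost asymmetric allylic alkylation of prochiral enolates and the racemic γ-allylation of 2-silyloxyfurans.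

Step 10
Reactants: 14 (2E)-4,4-dimethoxy-2-[(3E)-4-methyl-5-{(2S)-5-oxo-4-[(triethylsilyloxy)methyl]-2,5-dihydrofuran-2-yl}pent-3-en-1-yl]but-2-en-1-yl acetate
Product: 15 (2E)-2-{(3E)-5-[(2S)-4-(hydroxymethyl)-5-oxo-2,5-dihydrofuran-2-yl]-4-methylpent-3-en-1-yl}-4-oxobut-2-en-1-yl acetate
Conditions: AcOH/THF/H2O (3:1:1), 25 °C
Reagents that add atoms: water O
Why: Mild acid hydrolysis unmasks the enal (C6) and cleaves the triethylsilyl ether in one operation without touching the acetate or the base-sensitive C8 centre.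

Step 11
Reactants: 15 (2E)-2-{(3E)-5-[(2S)-4-(hydroxymethyl)-5-oxo-2,5-dihydrofuran-2-yl]-4-methylpent-3-en-1-yl}-4-oxobut-2-en-1-yl acetate
Product: 16 (2E)-2-{(3E)-5-[(2S)-4-(bromomethyl)-5-oxo-2,5-dihydrofuran-2-yl]-4-methylpent-3-en-1-yl}-4-oxobut-2-en-1-yl acetate
Conditions: NBS, Me2S, CH2Cl2, −30 → 0 °C
Reagents that add atoms: N-bromosuccinimide BrN1C(=O)CCC1=O
Why: Corey–Kim bromination (bromide displaces the alkoxysulfonium ion) converts the allylic alcohol into the bromide under neutral conditions that tolerate the aldehyde, which an Appel reagent would not.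

Step 12
Reactants: 16 (2E)-2-{(3E)-5-[(2S)-4-(bromomethyl)-5-oxo-2,5-dihydrofuran-2-yl]-4-methylpent-3-en-1-yl}-4-oxobut-2-en-1-yl acetate
Product: 18 [(3aS,4R,5E,9E,11aS)-4-hydroxy-10-methyl-3-methylidene-2-oxo-2,3,3a,4,7,8,11,11a-octahydrocyclodeca[b]furan-6-yl]methyl acetate, via allylchromium dichloride 17 (not isolated)
Conditions: CrCl2 (8 equiv), THF, 25 °C, 16 added by syringe pump to 0.003 M
Reagents that add atoms: none
Why: Nozaki–Hiyama–Kishi (Barbier-type) allylation in which the allylchromium adds to the tethered aldehyde through its γ-carbon C7 in a chair Zimmerman–Traxler transition state: attack anti to the C9 substituent on C8 gives the trans-lactone (C7), the ring-fixed E-type allyl geometry with an equatorial aldehyde substituent gives the anti C6/C7 relationship (C6 R), and the allylic transposition delivers the exo-methylene lactone and the ten-membered ring (the C7 descriptor of 18 reads S only because of a priority change in the free alcohol).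

Step 13
Reactants: 19 (2S)-3-bromo-2-hydroxy-2-methylpropanoic acid
Product: 21 (2R)-2,3-dihydroxy-2-methylpropanoic acid, via sodium (2R)-2-methyloxirane-2-carboxylate 20 (not isolated)
Conditions: NaOH (3 equiv), H2O, 0 → 70 °C; then HCl to pH 2, evaporation and extraction
Reagents that add atoms: sodium hydroxide [Na+].[OH-]
Why: Intramolecular Williamson closure to the epoxide and hydroxide opening at the primary carbon never touch the quaternary centre, so its configuration is retained (the descriptor changes from S to R only because OH replaces Br in the priority order).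

Step 14
Reactants: 21 (2R)-2,3-dihydroxy-2-methylpropanoic acid
Product: 23 (2R)-2-methyl-2,3-bis(trimethylsilyloxy)propanoyl chloride, via trimethylsilyl (2R)-2-methyl-2,3-bis(trimethylsilyloxy)propanoate 22 (not isolated)
Conditions: Me3SiCl (3.3 equiv), Et3N, CH2Cl2, 0 → 25 °C, salts filtered off; then (COCl)2 (1.05 equiv), DMF (cat.), 0 → 25 °C; concentrated and used crude
Reagents that add atoms: chlorotrimethylsilane C[Si](C)(C)Cl; oxalyl chloride ClC(=O)C(Cl)=O
Why: Persilylation followed by the Vilsmeier-type conversion of a silyl ester into the acid chloride under neutral conditions gives a protected acyl donor without touching the stereocentre.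

Step 15
Reactants: 18 [(3aS,4R,5E,9E,11aS)-4-hydroxy-10-methyl-3-methylidene-2-oxo-2,3,3a,4,7,8,11,11a-octahydrocyclodeca[b]furan-6-yl]methyl acetate; 23 (2R)-2-methyl-2,3-bis(trimethylsilyloxy)propanoyl chloride (2.5 equiv)
Product: 25 [(3aR,4R,5E,9E,11aS)-6-(acetyloxymethyl)-10-methyl-3-methylidene-2-oxo-2,3,3a,4,7,8,11,11a-octahydrocyclodeca[b]furan-4-yl] (2R)-2,3-dihydroxy-2-methylpropanoate, via bis-trimethylsilyl ether of the target 24 (not isolated)
Conditions: Et3N, DMAP, CH2Cl2, 0 → 25 °C; then citric acid, MeOH, 0 °C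
Reagents that add atoms: none
Why: DMAP-catalysed acylation of the C6 alcohol with retention at C6, followed by acid-catalysed methanolysis of the two labile trimethylsilyl ethers under conditions too mild to cyclise the germacradiene or cleave the acetate.

## Compound list

1 | triethyl phosphonoacetate | CCOC(=O)CP(=O)(OCC)OCC | starting material
2 | 5-bromo-2-methylpent-2-ene | CC(C)=CCCBr | starting material
3 | ethyl 2-(diethoxyphosphoryl)-6-methylhept-5-enoate (racemic) | CCOC(=O)C(CCC=C(C)C)P(=O)(OCC)OCC | intermediate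
4 | 2,2-dimethoxyacetaldehyde | COC(OC)C=O | starting material
5 | ethyl (2E)-4,4-dimethoxy-2-(4-methylpent-3-en-1-yl)but-2-enoate | CCOC(=O)/C(CCC=C(C)C)=C/C(OC)OC | intermediate
6 | (2E)-4,4-dimethoxy-2-(4-methylpent-3-en-1-yl)but-2-en-1-ol | OC/C(CCC=C(C)C)=C/C(OC)OC | intermediate
7 | (2E)-4,4-dimethoxy-2-(4-methylpent-3-en-1-yl)but-2-en-1-yl acetate | CC(=O)OC/C(CCC=C(C)C)=C/C(OC)OC | intermediate
8 | (2E)-2-[(3E)-5-hydroxy-4-methylpent-3-en-1-yl]-4,4-dimethoxybut-2-en-1-yl acetate | CC(=O)OC/C(CC/C=C(\C)CO)=C/C(OC)OC | intermediate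
9 | (2E)-4,4-dimethoxy-2-{(3E)-5-[(methoxycarbonyl)oxy]-4-methylpent-3-en-1-yl}but-2-en-1-yl acetate | CC(=O)OC/C(CC/C=C(\C)COC(=O)OC)=C/C(OC)OC | intermediate
10 | furan-3-ylmethanol | OCc1ccoc1 | starting material
11 | dimethyl {3-[(lithiooxy)methyl]furan-2-yl}boronate | [Li]OCc1ccoc1B(OC)OC | intermediate
12 | 3-(hydroxymethyl)furan-2(5H)-one | O=C1OCC=C1CO | intermediate
13 | triethyl({3-[(triethylsilyloxy)methyl]furan-2-yl}oxy)silane | CC[Si](CC)(CC)OCc1ccoc1O[Si](CC)(CC)CC | intermediate
14 | (2E)-4,4-dimethoxy-2-[(3E)-4-methyl-5-{(2S)-5-oxo-4-[(triethylsilyloxy)methyl]-2,5-dihydrofuran-2-yl}pent-3-en-1-yl]but-2-en-1-yl acetate | CC(=O)OC/C(CC/C=C(\C)C[C@@H]1OC(=O)C(CO[Si](CC)(CC)CC)=C1)=C/C(OC)OC | intermediate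
15 | (2E)-2-{(3E)-5-[(2S)-4-(hydroxymethyl)-5-oxo-2,5-dihydrofuran-2-yl]-4-methylpent-3-en-1-yl}-4-oxobut-2-en-1-yl acetate | CC(=O)OC/C(CC/C=C(\C)C[C@@H]1OC(=O)C(CO)=C1)=C/C=O | intermediate
16 | (2E)-2-{(3E)-5-[(2S)-4-(bromomethyl)-5-oxo-2,5-dihydrofuran-2-yl]-4-methylpent-3-en-1-yl}-4-oxobut-2-en-1-yl acetate | CC(=O)OC/C(CC/C=C(\C)C[C@@H]1OC(=O)C(CBr)=C1)=C/C=O | intermediate
17 | allylchromium dichloride derived from 16 (CrCl2 unit in place of Br, trivalent chromium) | CC(=O)OC/C(CC/C=C(\C)C[C@@H]1OC(=O)C(C[Cr](Cl)Cl)=C1)=C/C=O | intermediate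
18 | [(3aS,4R,5E,9E,11aS)-4-hydroxy-10-methyl-3-methylidene-2-oxo-2,3,3a,4,7,8,11,11a-octahydrocyclodeca[b]furan-6-yl]methyl acetate (6α-hydroxy, 7α-H, 8β-H core) | C=C1C(=O)O[C@H]2C/C(C)=C/CC/C(COC(C)=O)=C\[C@@H](O)[C@H]12 | intermediate
19 | (2S)-3-bromo-2-hydroxy-2-methylpropanoic acid | OC(=O)[C@](C)(O)CBr | starting material
20 | sodium (2R)-2-methyloxirane-2-carboxylate | [Na+].[O-]C(=O)[C@@]1(C)CO1 | intermediate
21 | (2R)-2,3-dihydroxy-2-methylpropanoic acid | OC(=O)[C@](C)(O)CO | intermediate
22 | trimethylsilyl (2R)-2-methyl-2,3-bis(trimethylsilyloxy)propanoate | C[Si](C)(C)OC(=O)[C@](C)(O[Si](C)(C)C)CO[Si](C)(C)C | intermediate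
23 | (2R)-2-methyl-2,3-bis(trimethylsilyloxy)propanoyl chloride | ClC(=O)[C@](C)(O[Si](C)(C)C)CO[Si](C)(C)C | intermediate
24 | [(3aR,4R,5E,9E,11aS)-6-(acetyloxymethyl)-10-methyl-3-methylidene-2-oxo-2,3,3a,4,7,8,11,11a-octahydrocyclodeca[b]furan-4-yl] (2R)-2-methyl-2,3-bis(trimethylsilyloxy)propanoate | C=C1C(=O)O[C@H]2C/C(C)=C/CC/C(COC(C)=O)=C\[C@@H](OC(=O)[C@](C)(O[Si](C)(C)C)CO[Si](C)(C)C)[C@H]12 | intermediate
25 | [(3aR,4R,5E,9E,11aS)-6-(acetyloxymethyl)-10-methyl-3-methylidene-2-oxo-2,3,3a,4,7,8,11,11a-octahydrocyclodeca[b]furan-4-yl] (2R)-2,3-dihydroxy-2-methylpropanoate | C=C1C(=O)O[C@H]2C/C(C)=C/CC/C(COC(C)=O)=C\[C@@H](OC(=O)[C@](C)(O)CO)[C@H]12 | target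

## Step count and risks

Total steps: 15. Longest linear sequence: 11 (steps 1–6, 9–12, 15).

Three steps most likely to fail:

Step 9. The enantioselective attack of a furanolate on a π-allyl palladium complex is unproven; the ee may be low, the sense is not predictable, and the C15 acetate could ionise in competition. The fallback sets out from 8 and 13 and gives up catalyst control. Alcohol 8 is converted with CBr4 and PPh3 into the primary allylic bromide F1. This is coupled with 13 under AgOCOCF3 promotion in CH2Cl2 at −78 → 0 °C (SN1-type γ-alkylation of the silyloxyfuran) to give the racemic butenolide F2. The enantiomers are separated by preparative chiral SFC, and the (S)-enantiomer re-enters the route as 14.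

Step 12. Closure of a ten-membered ring may give oligomers, the cis-fused lactone or the C6 epimer. The fallback sets out from 16 and replaces the transient allylchromium by an isolable reagent. Bromide 16 is borylated with B2pin2 and Pd2(dba)3 (cat.) in toluene at 25 °C, where the allylic bromide reacts much faster than the acetate, to give the primary pinacol allylboronate F3. F3 is cyclised at 0.002 M with Sc(OTf)3 (10 mol %) in toluene; this Lewis-acid-catalysed allylboration is stereospecific through a closed transition state and returns to the route at 18.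

Step 15. A hindered tertiary acid chloride with labile silyl ethers must acylate a hindered secondary alcohol. The fallback sets out from 21 and 18 and changes the protecting-group and activation strategy. Acid 21 is converted with 2,2-dimethoxypropane and TsOH into the acetonide acid F4. F4 is coupled to 18 under Yamaguchi conditions (2,4,6-trichlorobenzoyl chloride, Et3N, DMAP, toluene) to give the acetonide ester F5. The acetonide is removed with BiCl3 in MeCN/H2O at 25 °C, which returns to the route at 25.

Further compounds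
F1 | step 9 | (2E)-2-[(3E)-5-bromo-4-methylpent-3-en-1-yl]-4,4-dimethoxybut-2-en-1-yl acetate | CC(=O)OC/C(CC/C=C(\C)CBr)=C/C(OC)OC
F2 | step 9 | racemic (2E)-4,4-dimethoxy-2-[(3E)-4-methyl-5-{5-oxo-4-[(triethylsilyloxy)methyl]-2,5-dihydrofuran-2-yl}pent-3-en-1-yl]but-2-en-1-yl acetate | CC(=O)OC/C(CC/C=C(\C)CC1OC(=O)C(CO[Si](CC)(CC)CC)=C1)=C/C(OC)OC
F3 | step 12 | (2E)-2-{(3E)-4-methyl-5-[(2S)-5-oxo-4-[(4,4,5,5-tetramethyl-1,3,2-dioxaborolan-2-yl)methyl]-2,5-dihydrofuran-2-yl]pent-3-en-1-yl}-4-oxobut-2-en-1-yl acetate | CC(=O)OC/C(CC/C=C(\C)C[C@@H]1OC(=O)C(CB2OC(C)(C)C(C)(C)O2)=C1)=C/C=O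
F4 | step 15 | (4R)-2,2,4-trimethyl-1,3-dioxolane-4-carboxylic acid | OC(=O)[C@@]1(C)COC(C)(C)O1
F5 | step 15 | [(3aR,4R,5E,9E,11aS)-6-(acetyloxymethyl)-10-methyl-3-methylidene-2-oxo-2,3,3a,4,7,8,11,11a-octahydrocyclodeca[b]furan-4-yl] (4R)-2,2,4-trimethyl-1,3-dioxolane-4-carboxylate | C=C1C(=O)O[C@H]2C/C(C)=C/CC/C(COC(C)=O)=C\[C@@H](OC(=O)[C@@]3(C)COC(C)(C)O3)[C@H]12
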